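Monday's last reading leaves 59.0 % of the starting material not turned into product. The new flask has Monday's equivalents of second substrate but less enzyme, and the question is what it has made by 4.0 min.

the same everywhere: starting material 20 mM

| flask | second substrate | enzyme | remark | time |
|---|---|---|---|---|
| Tuesday's | 1.5 equiv | 0.0052 mol% | run made earlier |  |
| Saturday's | 2.2 equiv | 0.0052 mol% | run made earlier |  |
| Monday's | 3 equiv | 0.0078 mol% | run made earlier |  |
| flask | 3.00 equiv | 0.0052 mol% |  | 4.0 min |

| run | time / min | product / % |
|---|---|---|
| Tuesday's | 0.333 | 3 |
| Tuesday's | 0.833 | 8 |
| Tuesday's | 1.50 | 16 |
| Tuesday's | 2.50 | 21 |
| Saturday's | 0.333 | 8 |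
| Saturday's | 0.833 | 12 |
| Saturday's | 1.50 | 15 |
| Saturday's | 2.50 | 28 |
| Monday's | 0.667 | 16 |
| Monday's | 1.33 | 25 |
| Monday's | 2.00 | 38 |
| Monday's | 2.50 | 41 |

(standard deviation of a reading: 1.5 percentage points)

- the analysis behind the earlier runs scatters by 1.5 percentage points, standard deviation
- the reaction counts as stopped when no species that holds the starting material changes by six tenths of a point or more over the second half of the time

- which holds at 4.0 min: what has brought the reaction to rest, or that it has not come to rest (all of the starting material has reacted / forward and back rates have come level / no working catalyst is left / the second substrate has run out first / it is still moving)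
- amount of product at 4.0 min, in percent of the starting material charged

Two chemists dispute this flask, and both count turnovers.

The second chemist trusts a steady pace. Monday's first reading gives 3080 /min per enzyme charged. Held for 4.0 min on 0.0052 mol%, that pace would give 64.0 % product in the flask.

The first chemist answers from the same run. Over Monday's whole run to its last reading the average pace is 2100 /min, which is lower than the first figure. So she reads Monday's curve and does not extend its start. Her working assumption is the one Selwyn's test examines: with equal charges of starting material and second substrate, equal enzyme-minutes give equal product.

Monday time is 2.67 min. It is the flask's time scaled by its loading over Monday's loading, the point on Monday's curve with the flask's enzyme-minutes. That point lies just later than Monday's last reading, which stands at 41 % after 2.50 min. So her step beyond the readings is short.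

The forecast takes her side, with 44 % and the verdict "it is still moving". Its ground: “The flask matches Monday's concentrations with two-thirds of the enzyme”.

The flask gives 42.0 %, and it is still moving.

    ternary complex ⇌ enzyme + product (K = 0.0160 M, k = 72.0 /s)
    second substrate + enzyme → spent catalyst (k = 0.0560 /M/s)
    second substrate + starting complex ⇌ ternary complex (K = 140 /M, k = 7.90 × 10⁵ /M/s)
    starting material + enzyme ⇌ starting complex (K = 18.0 /M, k = 2.70 × 10⁵ /M/s)

Product in the flask climbs from 25.6 % at 2.00 min to 42.0 % at 4.00 min, which is 22 percentage points below the steady pace. Monday's last reading, taken 0.170 min short of the flask's Monday time, stands 1 point below the flask, which at 4.00 min has 20.3 % of its catalyst as spent catalyst. The steady pace keeps the early region. The same flask read at 1.0 min has a Monday time of 0.667 min, Monday's first reading, so both views give 16 % there. That flask gives 14.0 %, with 4.89 % of its catalyst as spent catalyst, and Monday's reading carries a scatter of 1.5 points.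

(The data are calculated with constants of no real substance, noise included.)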